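**Plan**

- Retrosynthesis: the seven MOM acetals come off last. Before that the pyranone of the flavonol is cut at O1–C2 and at C3–OH, which uncovers a 2'-hydroxychalcone on the C3 aryl ring of the cyclohexene. Its Cα=Cβ bond is cut to an aryl aldehyde and a 2-hydroxyacetophenone, and the cyclohexene is cut at C3–C4 and C5–C6 into a formyl-bearing (E)-1-aryl-3-methylbutadiene and a MOM-protected 2'-hydroxychalcone.
- Forward order: a Diels–Alder reaction makes the cyclohexene first, the freed phenol is capped, a Claisen–Schmidt condensation attaches the future ring A, alkaline peroxide closes the pyranone as the last ring, and deprotection ends the route.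
- Stereochemistry: C3, C4 and C5 are all set in the cycloaddition, promoted by a boron complex of (S)-VANOL (exo approach, all-trans, 3R,4R,5S; C4/C5 trans comes from the (E)-enone). No later step makes or breaks a lasting stereocentre, and C4, the only enolisable one, is already the all-equatorial epimer.
- Enabling feature: C5 of the chromenone (ring A) carries hydrogen, not hydroxyl, so the chalcone has hydrogen at C6'. With that position free, alkaline peroxide closes the six-membered pyranone (flavonol) and not the five-membered aurone, and the nucleophilic oxidant ignores the electron-rich C1=C2 ring alkene.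

Key step: step 10

Assumption: the (S)-VANOL boron complex is taken to shield the enone face that leads to the (3R,4R,5S) adduct; if the sense proves opposite, (R)-VANOL is used in step 7 with no other change.

Numbering of the cyclohexene used throughout: C1 carries the methyl group, C2 is the alkene CH, C3 the flavonol-bearing aryl group, C4 the aroyl group, C5 the second aryl group, C6 is CH2.

**Route**

Step 1
Reactants: 1 2,4-dihydroxyacetophenone
Product: 2 2-hydroxy-4-(methoxymethoxy)acetophenone
Conditions: MOMCl (1.1 equiv), K2CO3, acetone, 0 °C → rt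
Reagents that add atoms: chloromethyl methyl ether (MOMCl), COCCl
Why: Williamson-type MOM ether formation is selective for the 4-hydroxyl because the 2-hydroxyl is held in a hydrogen bond to the ketone and is far less nucleophilic under carbonate conditions.

Step 2
Reactants: 3 2,4-dihydroxybenzaldehyde
Product: 4 2,4-bis(methoxymethoxy)benzaldehyde
Conditions: MOMCl (3 equiv), K2CO3, acetone, reflux
Reagents that add atoms: chloromethyl methyl ether (MOMCl), COCCl
Why: The same Williamson-type MOM ether formation, run with excess reagent at reflux, should cap both phenols, including the hydrogen-bonded 2-hydroxyl.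

Step 3
Reactants: 2 2-hydroxy-4-(methoxymethoxy)acetophenone; 4 2,4-bis(methoxymethoxy)benzaldehyde
Product: 5 (E)-3-[2,4-bis(methoxymethoxy)phenyl]-1-[2-hydroxy-4-(methoxymethoxy)phenyl]prop-2-en-1-one
Conditions: KOH, EtOH/H2O, 0 °C → rt
Reagents that add atoms: none
Why: Claisen–Schmidt condensation of a methyl ketone with a non-enolisable aldehyde gives the conjugated (E)-enone as the thermodynamic product, and the 2'-hydroxyl is carried through as its phenoxide.

Step 4
Reactants: 4 2,4-bis(methoxymethoxy)benzaldehyde
Product: 9 3-iodo-2,4-bis(methoxymethoxy)benzaldehyde, via lithium amino alkoxide 6 (not isolated), via aryllithium 7 (not isolated), via iodinated amino alkoxide 8 (not isolated)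
Conditions: 1-methylpiperazine, n-BuLi, THF, −20 °C, then 4; n-BuLi, −20 → 0 °C; I2, −78 °C → rt; H2O
Reagents that add atoms: iodine, II
Why: Directed ortho-metalation with in situ protection of the aldehyde: the lithium amide adds to the formyl group to give 6, the two MOM ethers together direct n-BuLi to the carbon between them (7), iodine traps the aryllithium (8) and water returns the aldehyde.

Step 5
Reactants: 10 2-methylbut-1-en-3-yne
Product: 11 (E)-4,4,5,5-tetramethyl-2-(3-methylbuta-1,3-dien-1-yl)-1,3,2-dioxaborolane
Conditions: HBpin, Cp2Zr(H)Cl (5 mol %), Et3N (10 mol %), CH2Cl2, rt, sealed tube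
Reagents that add atoms: pinacolborane (HBpin), CC1(C)OBOC1(C)C
Why: Zirconium-catalysed hydroboration of a terminal alkyne: syn, anti-Markovnikov addition of H–B gives the (E)-alkenylboronate, and the 1,1-disubstituted alkene is not touched.

Step 6
Reactants: 9 3-iodo-2,4-bis(methoxymethoxy)benzaldehyde; 11 (E)-4,4,5,5-tetramethyl-2-(3-methylbuta-1,3-dien-1-yl)-1,3,2-dioxaborolane
Product: 12 2,4-bis(methoxymethoxy)-3-[(1E)-3-methylbuta-1,3-dien-1-yl]benzaldehyde
Conditions: Pd(OAc)2, SPhos, K3PO4, toluene/H2O, 70 °C
Reagents that add atoms: none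
Why: Suzuki–Miyaura coupling: the electron-rich biaryl phosphine lets zerovalent palladium insert into the doubly ortho-substituted aryl iodide, the alkenyl group is transferred with retention of its (E) geometry, and the aldehyde and MOM ethers are inert to the mild phosphate base.

Step 7
Reactants: 5 (E)-3-[2,4-bis(methoxymethoxy)phenyl]-1-[2-hydroxy-4-(methoxymethoxy)phenyl]prop-2-en-1-one; 12 2,4-bis(methoxymethoxy)-3-[(1E)-3-methylbuta-1,3-dien-1-yl]benzaldehyde
Product: 13 (3R,4R,5S)-all-trans cycloadduct: 1-methylcyclohexene with 3-formyl-2,6-bis(methoxymethoxy)phenyl at C3, 2-hydroxy-4-(methoxymethoxy)benzoyl at C4 and 2,4-bis(methoxymethoxy)phenyl at C5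
Conditions: (S)-VANOL (1.2 equiv), BH3·THF, AcOH, THF, rt, evaporate; then 5 and 12 (2 equiv), 5 Å MS, PhCF3, rt; aq. NaHCO3; chromatography (removes any 3,4-cis adduct)
Reagents that add atoms: none
Why: Chiral boron-promoted Diels–Alder reaction of a 2'-hydroxychalcone, a known way to this class of aryl cyclohexenes: the phenol and ketone of 5 bind the VANOL-bound boron, which lowers the LUMO of the enone, the CH2 terminus of the diene bonds to the β-carbon, the biaryl ligand shields one enone face (absolute configuration) and keeps the aryl group of the diene away from the chelate (exo, so C3/C4 trans), and the (E)-alkene carries its geometry into C4/C5 trans, giving the 3R,4R,5S all-trans adduct.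

Step 8
Reactants: 13 (3R,4R,5S)-all-trans cycloadduct with free 2-hydroxyl on the aroyl group
Product: 14 (3R,4R,5S)-hexa-MOM aldehyde: 1-methylcyclohexene with 3-formyl-2,6-bis(methoxymethoxy)phenyl at C3, 2,4-bis(methoxymethoxy)benzoyl at C4 and 2,4-bis(methoxymethoxy)phenyl at C5
Conditions: NaH (1.2 equiv), MOMCl, DMF, 0 °C
Reagents that add atoms: chloromethyl methyl ether (MOMCl), COCCl
Why: Williamson-type MOM ether formation of the sodium phenoxide, needed so that the aryl ketone at C4 has no free ortho-hydroxyl in the peroxide step; a slight excess of NaH removes only the phenolic proton, and C4 already has its more stable all-equatorial configuration.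

Step 9
Reactants: 14 (3R,4R,5S)-hexa-MOM aldehyde; 2 2-hydroxy-4-(methoxymethoxy)acetophenone
Product: 15 (3R,4R,5S)-core-bound 2'-hydroxychalcone: as 14 but with (E)-3-[2-hydroxy-4-(methoxymethoxy)phenyl]-3-oxoprop-1-enyl in place of the formyl group
Conditions: KOH, EtOH/THF/H2O, rt
Reagents that add atoms: none
Why: Claisen–Schmidt condensation of the non-enolisable aryl aldehyde with methyl ketone 2 gives the (E)-2'-hydroxychalcone, while the ketone at C4 has only one hindered tertiary α-hydrogen, cannot condense, and can at most be returned by base to the all-trans arrangement it already has.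

Step 10
Reactants: 15 (3R,4R,5S)-core-bound 2'-hydroxychalcone
Product: 17 (3R,4R,5S)-hepta-MOM flavonol with free 3-hydroxyl, via dihydroflavonol 16 (not isolated)
Conditions: 30% aq. H2O2, aq. NaOH, MeOH/THF, 0 °C → rt
Reagents that add atoms: hydrogen peroxide, OO
Why: Algar–Flynn–Oyamada oxidation, a known reaction of 2'-hydroxychalcones: in alkaline peroxide the phenoxide adds to the enone β-carbon (oxa-Michael) and the enolate so formed is hydroxylated at the α-carbon by H2O2, giving trans-dihydroflavonol 16, which the same medium dehydrogenates to the flavonol, so that O1–C2 and C3–OH are made and the pyranone is closed. The ring closes 6-endo-trig at the benzylic β-carbon; the 5-exo closure at the α-carbon that leads to aurones is known to take over only when C6' of ring A is substituted, and here C6' carries hydrogen because the target has no 5-hydroxyl. No lasting stereocentre is formed: the two sp3 carbons of 16 arise as a trans pair of either sense and become sp2 again, and C3, C4 and C5 of the cyclohexene are not involved. The step needs chemoselectivity between two alkenes, and the oxidant supplies it, since hydroperoxide anion is a nucleophile that attacks the electron-poor enone and not the electron-rich trisubstituted C1=C2 bond that an electrophilic oxidant would epoxidise. It also needs the aryl ketone at C4 to survive, which is secured by its MOM-capped ortho- and para-oxygens (no phenoxide to drive a Dakin-type aryl migration) and by C4 already being the all-equatorial epimer, so that enolisation by hydroxide changes nothing.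

Step 11
Reactants: 17 (3R,4R,5S)-hepta-MOM flavonol
Product: 18 target CNP0190989.1
Conditions: HCl (3 M in MeOH), THF, 0 °C → rt; NaHCO3 quench as soon as the last acetal is gone
Reagents that add atoms: none
Why: Acid-catalysed acetal exchange with methanol (MOM cleavage) frees the seven phenols, and at low temperature it should outrun protonation of the trisubstituted alkene, whose capture by a neighbouring phenol would in any case require the all-equatorial ring to flip into an all-axial conformer.

**Compound list**

1 | 2,4-dihydroxyacetophenone | CC(=O)c1ccc(O)cc1O | starting material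
2 | 2-hydroxy-4-(methoxymethoxy)acetophenone | CC(=O)c1ccc(OCOC)cc1O | intermediate
3 | 2,4-dihydroxybenzaldehyde | O=Cc1ccc(O)cc1O | starting material
4 | 2,4-bis(methoxymethoxy)benzaldehyde | O=Cc1ccc(OCOC)cc1OCOC | intermediate
5 | (E)-3-[2,4-bis(methoxymethoxy)phenyl]-1-[2-hydroxy-4-(methoxymethoxy)phenyl]prop-2-en-1-one | O=C(/C=C/c1ccc(OCOC)cc1OCOC)c1ccc(OCOC)cc1O | intermediate
6 | lithium [2,4-bis(methoxymethoxy)phenyl](4-methylpiperazin-1-yl)methanolate (racemic at the carbinol carbon) | [Li+].[O-]C(N1CCN(C)CC1)c1ccc(OCOC)cc1OCOC | intermediate (not isolated)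
7 | 3-lithio derivative of 6 (lithium between the two MOM ethers) | [Li+].[O-]C(N1CCN(C)CC1)c1ccc(OCOC)c([Li])c1OCOC | intermediate (not isolated)
8 | lithium [3-iodo-2,4-bis(methoxymethoxy)phenyl](4-methylpiperazin-1-yl)methanolate | [Li+].[O-]C(N1CCN(C)CC1)c1ccc(OCOC)c(I)c1OCOC | intermediate (not isolated)
9 | 3-iodo-2,4-bis(methoxymethoxy)benzaldehyde | O=Cc1ccc(OCOC)c(I)c1OCOC | intermediate
10 | 2-methylbut-1-en-3-yne | C#CC(C)=C | starting material
11 | (E)-4,4,5,5-tetramethyl-2-(3-methylbuta-1,3-dien-1-yl)-1,3,2-dioxaborolane | CC(=C)/C=C/B1OC(C)(C)C(C)(C)O1 | intermediate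
12 | 2,4-bis(methoxymethoxy)-3-[(1E)-3-methylbuta-1,3-dien-1-yl]benzaldehyde | O=Cc1ccc(OCOC)c(/C=C/C(C)=C)c1OCOC | intermediate
13 | (3R,4R,5S)-all-trans cycloadduct: 3-[3-formyl-2,6-bis(methoxymethoxy)phenyl]-4-[2-hydroxy-4-(methoxymethoxy)benzoyl]-5-[2,4-bis(methoxymethoxy)phenyl]-1-methylcyclohex-1-ene | CC1=C[C@@H](c2c(OCOC)ccc(C=O)c2OCOC)[C@H](C(=O)c2ccc(OCOC)cc2O)[C@@H](c2ccc(OCOC)cc2OCOC)C1 | intermediate
14 | (3R,4R,5S)-hexa-MOM aldehyde: 3-[3-formyl-2,6-bis(methoxymethoxy)phenyl]-4-[2,4-bis(methoxymethoxy)benzoyl]-5-[2,4-bis(methoxymethoxy)phenyl]-1-methylcyclohex-1-ene | CC1=C[C@@H](c2c(OCOC)ccc(C=O)c2OCOC)[C@H](C(=O)c2ccc(OCOC)cc2OCOC)[C@@H](c2ccc(OCOC)cc2OCOC)C1 | intermediate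
15 | (3R,4R,5S)-core-bound 2'-hydroxychalcone (key-step precursor): 14 with the formyl group replaced by (E)-CH=CH–C(=O)–[2-hydroxy-4-(methoxymethoxy)phenyl] | CC1=C[C@@H](c2c(OCOC)ccc(/C=C/C(=O)c3ccc(OCOC)cc3O)c2OCOC)[C@H](C(=O)c2ccc(OCOC)cc2OCOC)[C@@H](c2ccc(OCOC)cc2OCOC)C1 | intermediate
16 | (3R,4R,5S)-core-bound trans-3-hydroxy-7-(methoxymethoxy)chroman-4-one (dihydroflavonol; the chromanone C2/C3 pair is trans, of either absolute sense, and is not drawn) | CC1=C[C@@H](c2c(OCOC)ccc(C3Oc4cc(OCOC)ccc4C(=O)C3O)c2OCOC)[C@H](C(=O)c2ccc(OCOC)cc2OCOC)[C@@H](c2ccc(OCOC)cc2OCOC)C1 | intermediate (not isolated)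
17 | (3R,4R,5S)-hepta-MOM flavonol (key-step product): 3-hydroxy-7-(methoxymethoxy)-4H-chromen-4-one attached through its C2 to the C3 aryl ring of the fully MOM-protected core | CC1=C[C@@H](c2c(OCOC)ccc(-c3oc4cc(OCOC)ccc4c(=O)c3O)c2OCOC)[C@H](C(=O)c2ccc(OCOC)cc2OCOC)[C@@H](c2ccc(OCOC)cc2OCOC)C1 | intermediate
18 | CNP0190989.1: (3R,4R,5S)-all-trans 4-(2,4-dihydroxybenzoyl)-5-(2,4-dihydroxyphenyl)-3-[2,6-dihydroxy-3-(3,7-dihydroxy-4-oxo-4H-chromen-2-yl)phenyl]-1-methylcyclohex-1-ene | CC1=C[C@@H](c2c(O)ccc(-c3oc4cc(O)ccc4c(=O)c3O)c2O)[C@H](C(=O)c2ccc(O)cc2O)[C@@H](c2ccc(O)cc2O)C1 | target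

**Step count and risks**

Total steps: 11. Longest linear sequence: 8 steps (from 3 through steps 2, 4, 6, 7, 8, 9, 10 and 11).

Steps most likely to fail:

1. Step 7. The ligand may not discriminate the faces of the boron-bound enone well enough, the exo preference may be weak, or the formyl group of the diene may tie up the boron promoter and stall the reaction. The fallback gives up asymmetric induction in favour of resolution. It sets out again from 5 and 12: cycloaddition on Ag nanoparticles supported on SiO2 (zerovalent silver, CH2Cl2, 50 °C), a known non-chiral catalyst for 2'-hydroxychalcone cycloadditions, should give, after chromatographic removal of the 3,4-cis isomer, the racemic all-trans adduct F1. Preparative chromatography on a chiral stationary phase (amylose tris(3,5-dimethylphenylcarbamate)) then separates the enantiomers, and the (3R,4R,5S) antipode rejoins the route as 13.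

2. Step 10. Ring closure and oxidation are coupled in one pot, so the closure may drift to the five-membered ring, or the hindered enone may react too slowly and peroxide may degrade the electron-rich rings. The fallback uncouples epoxidation from closure and sets out from 15. The 2'-hydroxyl is masked with allyl bromide and K2CO3 in acetone to give the allyl ether F2. Weitz–Scheffer epoxidation (H2O2, NaOH, MeOH/THF) of this enone, which now has no internal nucleophile, should give the trans-epoxy ketone F3. Pd(PPh3)4 with K2CO3 in MeOH then removes the allyl group, and the 2'-hydroxy epoxy ketone F4 formed in the flask should open its epoxide at the benzylic carbon, activated by the 2,4-dialkoxyaryl ring, in the 6-endo mode. This rejoins the route at 16, which is isolated here and dehydrogenated to 17 with the alkaline peroxide of step 10.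

3. Step 11. Seven acetals need prolonged acid, during which the ring alkene may be protonated and then migrate or be captured by a phenol. The fallback avoids protic acid and sets out from 17. TMSOTf with 2,2'-bipyridyl in CH2Cl2 (0 °C → rt) exchanges each aryl MOM ether for a silyl ether under non-protic conditions, and silylates the free 3-hydroxyl as well, to give the octakis(trimethylsilyl) ether F5. Stirring with water at neutral pH hydrolyses the aryl silyl ethers and returns to the route at 18.

**Further compounds**

F1 | step 7 | racemic all-trans cycloadduct (13 together with its mirror image) | CC1=C[C@@H](c2c(OCOC)ccc(C=O)c2OCOC)[C@H](C(=O)c2ccc(OCOC)cc2O)[C@@H](c2ccc(OCOC)cc2OCOC)C1.CC1=C[C@H](c2c(OCOC)ccc(C=O)c2OCOC)[C@@H](C(=O)c2ccc(OCOC)cc2O)[C@H](c2ccc(OCOC)cc2OCOC)C1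
F2 | step 10 | 2'-O-allyl ether of chalcone 15 | CC1=C[C@@H](c2c(OCOC)ccc(/C=C/C(=O)c3ccc(OCOC)cc3OCC=C)c2OCOC)[C@H](C(=O)c2ccc(OCOC)cc2OCOC)[C@@H](c2ccc(OCOC)cc2OCOC)C1
F3 | step 10 | trans-α,β-epoxy ketone from F2 (either epoxide sense, not drawn) | CC1=C[C@@H](c2c(OCOC)ccc(C3OC3C(=O)c3ccc(OCOC)cc3OCC=C)c2OCOC)[C@H](C(=O)c2ccc(OCOC)cc2OCOC)[C@@H](c2ccc(OCOC)cc2OCOC)C1
F4 | step 10 | 2'-hydroxy epoxy ketone formed in the flask on deallylation of F3 | CC1=C[C@@H](c2c(OCOC)ccc(C3OC3C(=O)c3ccc(OCOC)cc3O)c2OCOC)[C@H](C(=O)c2ccc(OCOC)cc2OCOC)[C@@H](c2ccc(OCOC)cc2OCOC)C1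
F5 | step 11 | octakis(trimethylsilyl) ether of the target | CC1=C[C@@H](c2c(O[Si](C)(C)C)ccc(-c3oc4cc(O[Si](C)(C)C)ccc4c(=O)c3O[Si](C)(C)C)c2O[Si](C)(C)C)[C@H](C(=O)c2ccc(O[Si](C)(C)C)cc2O[Si](C)(C)C)[C@@H](c2ccc(O[Si](C)(C)C)cc2O[Si](C)(C)C)C1
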